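## Retrosynthetic overview

- The target is the 9''-methyl ester of lithospermic acid. The last C–C bond (C4 of ring A to the acrylate) comes from a carboxylate-directed C–H olefination of a (2S,3S)-dihydrobenzofuran-3-carboxylic acid with the acrylate of MOM-protected methyl (R)-danshensuate (chiral pool), followed by global MOM removal.
- The dihydrofuran ring (ring B) is the only ring made in the route; rings A, C and D are bought. It is closed by O1–C2 bond formation in an enantioselective oxypalladation/methoxycarbonylation that joins an achiral (E)-2-hydroxystilbene, CO and MeOH in one operation, setting C2 and C3 and creating the C3 carboxyl carbon.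
- Enabling feature: C2 is benzylic to the 3,4-dioxygenated ring C, so it carries the positive charge of a palladium-bound C2=C3 alkene, and O1 sits on C7a ortho to the C3a–C3 bond. Closure at C2 therefore leaves palladium on C3, where the exocyclic carboxyl carbon belongs. The trans C2/C3 relationship equals anti addition of O1 and CO across the E alkene, and the new C3 carboxyl then directs the C4–H olefination.
- The stilbene comes from a Heck union of 2-ethenyl-6-(methoxymethoxy)phenol (from 2,3-dihydroxybenzaldehyde) with 4-bromo-1,2-bis(methoxymethoxy)benzene.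

Key step: step 5

Assumption: the sense of induction of the chiral ligand in step 5 cannot be predicted with confidence, so the ligand antipode that leads to the (2S,3S) series is to be used (both are accessible) and the assignment checked at acid 9; (R)-danshensu free acid is taken as the commercial chiral-pool material.

## Route

Step 1
Reactants: 1 2,3-dihydroxybenzaldehyde
Product: 2 2-hydroxy-3-(methoxymethoxy)benzaldehyde
Conditions: NaH (2.2 equiv), DMSO, 20 °C; then MOMCl (1.0 equiv), 20 °C; dilute HCl work-up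
Reagents that add atoms: chloromethyl methyl ether (MOMCl), COCCl
Why: Regioselective Williamson O-alkylation via the dianion: the 2-phenoxide is delocalised into and chelated by the ortho formyl group, so the more nucleophilic 3-phenoxide should take up the single equivalent of MOMCl.

Step 2
Reactants: 2 2-hydroxy-3-(methoxymethoxy)benzaldehyde
Product: 3 2-ethenyl-6-(methoxymethoxy)phenol
Conditions: Ph3PCH3Br (2.4 equiv), KOtBu (2.4 equiv), THF, 0 °C to rt
Reagents that add atoms: methyltriphenylphosphonium bromide, C[P+](c1ccccc1)(c1ccccc1)c1ccccc1.[Br-]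
Why: Wittig methylenation; the excess ylide covers the phenol proton, the phenoxide aldehyde still reacts with the unstabilised ylide, and the MOM acetal is inert to base.

Step 3
Reactants: 4 4-bromobenzene-1,2-diol
Product: 5 4-bromo-1,2-bis(methoxymethoxy)benzene
Conditions: MOMCl (2.5 equiv), i-Pr2NEt (3 equiv), CH2Cl2, 0 °C to rt
Reagents that add atoms: chloromethyl methyl ether (MOMCl), COCCl
Why: Williamson-type O-alkylation (MOM protection) of both phenols under amine base; no selectivity is required.

Step 4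
Reactants: 3 2-ethenyl-6-(methoxymethoxy)phenol; 5 4-bromo-1,2-bis(methoxymethoxy)benzene
Product: 6 2-{(E)-2-[3,4-bis(methoxymethoxy)phenyl]ethenyl}-6-(methoxymethoxy)phenol
Conditions: Pd(OAc)2 (5 mol%), P(o-tol)3 (10 mol%), Et3N (2 equiv), DMF, 100 °C
Reagents that add atoms: none
Why: Mizoroki–Heck reaction: the aryl–palladium species adds to the terminal alkene carbon and syn β-hydride elimination should give the E-stilbene; the free phenol is tolerated and, with no oxidant present, oxidative cyclisation to a benzofuran cannot occur.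

Step 5
Reactants: 6 2-{(E)-2-[3,4-bis(methoxymethoxy)phenyl]ethenyl}-6-(methoxymethoxy)phenol
Product: 7 methyl (2S,3S)-2-[3,4-bis(methoxymethoxy)phenyl]-7-(methoxymethoxy)-2,3-dihydro-1-benzofuran-3-carboxylate (2,3-trans)
Conditions: Pd(OCOCF3)2 (10 mol%), Bn-BOXAX [2,2'-bis(4-benzyl-4,5-dihydro-1,3-oxazol-2-yl)-1,1'-binaphthyl, axis and oxazoline centres of like configuration] (12 mol%, used as whichever enantiomer delivers 7), p-benzoquinone (2 equiv), CO (3 atm), MeOH/CH2Cl2 3:1, 0 °C
Reagents that add atoms: carbon monoxide, [C-]#[O+]; methanol, CO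
Why: Proposed new method: the cationic bis(oxazoline) complex of divalent palladium binds one face of the C2=C3 alkene of 6, O1–H (on C7a) attacks C2 from the opposite face, and the resulting π-benzyl-stabilised Pd–C3 bond inserts CO with retention before methanolysis of the acylpalladium releases ester 7 and zerovalent palladium, which p-benzoquinone reoxidises. The closest known reaction types are the enantioselective domino Wacker cyclisation/methoxycarbonylation of o-alkenylphenols with the same catalyst system (6-exo closure on a trisubstituted alkene) and the oxidative cyclisation of 2-hydroxystilbenes to 2-arylbenzofurans by divalent palladium (the same O1–C2 closure, ended there by β-hydride elimination); new is the capture of the secondary benzylic Pd–C3 bond by CO and enantiocontrol in this closure mode. The dihydrofuran ring (ring B) closes in the 5-endo-trig mode, which is workable because C2 is benzylic to the 3,4-dioxygenated ring C and carries most of the positive charge of the palladium-bound alkene. C2 is set by the ligand-controlled choice of alkene face, and C3 follows from it, since anti addition of O1 and Pd across the E alkene and CO insertion with retention place aryl and ester trans (also the thermodynamic arrangement). The step needs CO insertion to outrun syn β-hydride elimination of H–C2, which the chelating ligand plus CO (no free cis site), 0 °C and 3 atm CO should secure, and it needs oxypalladation to outrun aryloxycarbonylation of the phenol, which the base-free medium should secure; attack at C3 is excluded because it would close a four-membered ring.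

Step 6
Reactants: 7 methyl (2S,3S)-2-[3,4-bis(methoxymethoxy)phenyl]-7-(methoxymethoxy)-2,3-dihydro-1-benzofuran-3-carboxylate
Product: 9 (2S,3S)-2-[3,4-bis(methoxymethoxy)phenyl]-7-(methoxymethoxy)-2,3-dihydro-1-benzofuran-3-carboxylic acid, via trimethylstannyl ester 8 (not isolated)
Conditions: Me3SnOH (6 equiv), 1,2-dichloroethane, 80 °C; then 0.5 M aq. HCl wash, 0 °C
Reagents that add atoms: trimethyltin hydroxide, C[Sn](C)(C)O
Why: Trimethyltin hydroxide ester cleavage (acyl transfer to a tin carboxylate under near-neutral conditions) should hydrolyse the methyl ester without forming the C3 enolate, so the C3 configuration and the MOM acetals stay intact, and the brief cold acid wash frees the acid.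

Step 7
Reactants: 10 (2R)-3-(3,4-dihydroxyphenyl)-2-hydroxypropanoic acid ((R)-danshensu)
Product: 11 methyl (2R)-3-(3,4-dihydroxyphenyl)-2-hydroxypropanoate
Conditions: conc. H2SO4 (cat.), MeOH, reflux, argon
Reagents that add atoms: methanol, CO
Why: Fischer esterification; the α-hydroxy acid esterifies under acid catalysis and its stereocentre, taken from the chiral pool, is not enolised under these conditions.

Step 8
Reactants: 11 methyl (2R)-3-(3,4-dihydroxyphenyl)-2-hydroxypropanoate
Product: 12 methyl (2R)-3-[3,4-bis(methoxymethoxy)phenyl]-2-hydroxypropanoate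
Conditions: MOMCl (2.3 equiv), K2CO3 (2.5 equiv), acetone, 0 °C to rt, argon
Reagents that add atoms: chloromethyl methyl ether (MOMCl), COCCl
Why: Chemoselective Williamson O-alkylation: K2CO3 deprotonates only the two phenols, so the secondary alcohol should stay free and the stereocentre untouched.

Step 9
Reactants: 12 methyl (2R)-3-[3,4-bis(methoxymethoxy)phenyl]-2-hydroxypropanoate
Product: 13 methyl (2R)-3-[3,4-bis(methoxymethoxy)phenyl]-2-(prop-2-enoyloxy)propanoate
Conditions: acryloyl chloride (1.3 equiv), Et3N (1.5 equiv), CH2Cl2, −20 to 0 °C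
Reagents that add atoms: acryloyl chloride, C=CC(=O)Cl
Why: O-acylation of the secondary alcohol by the acid chloride under amine base (esterification) at low temperature, which should leave the α-stereocentre unchanged.

Step 10
Reactants: 9 (2S,3S)-2-[3,4-bis(methoxymethoxy)phenyl]-7-(methoxymethoxy)-2,3-dihydro-1-benzofuran-3-carboxylic acid; 13 methyl (2R)-3-[3,4-bis(methoxymethoxy)phenyl]-2-(prop-2-enoyloxy)propanoate
Product: 14 (2S,3S)-2-[3,4-bis(methoxymethoxy)phenyl]-4-[(E)-3-{[(2R)-3-[3,4-bis(methoxymethoxy)phenyl]-1-methoxy-1-oxopropan-2-yl]oxy}-3-oxoprop-1-enyl]-7-(methoxymethoxy)-2,3-dihydro-1-benzofuran-3-carboxylic acid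
Conditions: Pd(OAc)2 (10 mol%), Ac-Ile-OH (20 mol%), KHCO3 (2 equiv), O2 (1 atm), t-AmOH, 85 °C; dilute HCl work-up
Reagents that add atoms: none
Why: Carboxylate-directed ortho C–H olefination of an arylacetic acid (Fujiwara–Moritani-type dehydrogenative Heck reaction with an amino-acid ligand): the C3 carboxylate should form a six-membered palladacycle at C4, the only free ortho position of ring A, and insertion/β-hydride elimination give the E-cinnamate while O2 reoxidises palladium and no stereocentre is involved.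

Step 11
Reactants: 14 the penta-MOM acid from step 10
Product: 15 (2S,3S)-2-(3,4-dihydroxyphenyl)-4-[(E)-3-{[(2R)-3-(3,4-dihydroxyphenyl)-1-methoxy-1-oxopropan-2-yl]oxy}-3-oxoprop-1-enyl]-7-hydroxy-2,3-dihydro-1-benzofuran-3-carboxylic acid (target)
Conditions: 3 M aq. HCl/THF 1:4, 40 °C, argon
Reagents that add atoms: none
Why: Acid-catalysed acetal hydrolysis should remove all five MOM groups; alcohol-free aqueous THF avoids transesterification and Fischer esterification, and the two esters, the E-alkene and the three stereocentres should be stable to dilute acid at this temperature.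

## Compound list

1 | 2,3-dihydroxybenzaldehyde | O=Cc1cccc(O)c1O | starting material
2 | 2-hydroxy-3-(methoxymethoxy)benzaldehyde | O=Cc1cccc(OCOC)c1O | intermediate
3 | 2-ethenyl-6-(methoxymethoxy)phenol | C=Cc1cccc(OCOC)c1O | intermediate
4 | 4-bromobenzene-1,2-diol | Oc1ccc(Br)cc1O | starting material
5 | 4-bromo-1,2-bis(methoxymethoxy)benzene | COCOc1ccc(Br)cc1OCOC | intermediate
6 | 2-{(E)-2-[3,4-bis(methoxymethoxy)phenyl]ethenyl}-6-(methoxymethoxy)phenol | Oc1c(OCOC)cccc1/C=C/c1ccc(OCOC)c(OCOC)c1 | intermediate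
7 | methyl (2S,3S)-2-[3,4-bis(methoxymethoxy)phenyl]-7-(methoxymethoxy)-2,3-dihydro-1-benzofuran-3-carboxylate | c1ccc(OCOC)c2c1[C@H](C(=O)OC)[C@@H](c1ccc(OCOC)c(OCOC)c1)O2 | intermediate
8 | trimethylstannyl (2S,3S)-2-[3,4-bis(methoxymethoxy)phenyl]-7-(methoxymethoxy)-2,3-dihydro-1-benzofuran-3-carboxylate | c1ccc(OCOC)c2c1[C@H](C(=O)O[Sn](C)(C)C)[C@@H](c1ccc(OCOC)c(OCOC)c1)O2 | intermediate
9 | (2S,3S)-2-[3,4-bis(methoxymethoxy)phenyl]-7-(methoxymethoxy)-2,3-dihydro-1-benzofuran-3-carboxylic acid | c1ccc(OCOC)c2c1[C@H](C(=O)O)[C@@H](c1ccc(OCOC)c(OCOC)c1)O2 | intermediate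
10 | (2R)-3-(3,4-dihydroxyphenyl)-2-hydroxypropanoic acid | OC(=O)[C@@H](Cc1ccc(O)c(O)c1)O | starting material
11 | methyl (2R)-3-(3,4-dihydroxyphenyl)-2-hydroxypropanoate | COC(=O)[C@@H](Cc1ccc(O)c(O)c1)O | intermediate
12 | methyl (2R)-3-[3,4-bis(methoxymethoxy)phenyl]-2-hydroxypropanoate | COC(=O)[C@@H](Cc1ccc(OCOC)c(OCOC)c1)O | intermediate
13 | methyl (2R)-3-[3,4-bis(methoxymethoxy)phenyl]-2-(prop-2-enoyloxy)propanoate | COC(=O)[C@@H](Cc1ccc(OCOC)c(OCOC)c1)OC(=O)C=C | intermediate
14 | (2S,3S)-2-[3,4-bis(methoxymethoxy)phenyl]-4-[(E)-3-{[(2R)-3-[3,4-bis(methoxymethoxy)phenyl]-1-methoxy-1-oxopropan-2-yl]oxy}-3-oxoprop-1-enyl]-7-(methoxymethoxy)-2,3-dihydro-1-benzofuran-3-carboxylic acid | COC(=O)[C@@H](Cc1ccc(OCOC)c(OCOC)c1)OC(=O)/C=C/c1ccc(OCOC)c2c1[C@H](C(=O)O)[C@@H](c1ccc(OCOC)c(OCOC)c1)O2 | intermediate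
15 | (2S,3S)-2-(3,4-dihydroxyphenyl)-4-[(E)-3-{[(2R)-3-(3,4-dihydroxyphenyl)-1-methoxy-1-oxopropan-2-yl]oxy}-3-oxoprop-1-enyl]-7-hydroxy-2,3-dihydro-1-benzofuran-3-carboxylic acid | COC(=O)[C@@H](Cc1ccc(O)c(O)c1)OC(=O)/C=C/c1ccc(O)c2c1[C@H](C(=O)O)[C@@H](c1ccc(O)c(O)c1)O2 | target

## Step count and risks

Total step count: 11. Longest linear sequence: 7 steps (steps 1, 2, 4, 5, 6, 10, 11).

**Step 5 (proposed new method).** What may go wrong: β-hydride elimination of the Pd–C3 intermediate may outrun CO insertion and drain material to the aromatic benzofuran; carbonylation may start at the phenol oxygen instead of at the alkene; or the facial selection by the ligand may be weak. The fallback uses known chemistry only, sets out from 2 and 5 and comes back at 7. Ohira–Bestmann alkynylation of 2 (dimethyl (1-diazo-2-oxopropyl)phosphonate, K2CO3, MeOH) would give 2-ethynyl-6-(methoxymethoxy)phenol F1. Sonogashira coupling of F1 with 5 (Pd(PPh3)2Cl2, CuI, Et3N, 50 °C, kept mild to avoid premature cycloisomerisation) would give 2-{[3,4-bis(methoxymethoxy)phenyl]ethynyl}-6-(methoxymethoxy)phenol F2. The established carbonylative annulation of o-alkynylphenols (PdI2, thiourea, CBr4, Cs2CO3, CO, MeOH, 40 °C) would give methyl 2-[3,4-bis(methoxymethoxy)phenyl]-7-(methoxymethoxy)-1-benzofuran-3-carboxylate F3. Dissolving-metal conjugate reduction (Mg, MeOH/THF), which is known to give 2,3-trans products from 2-arylbenzofuran-3-carboxylates, would give racemic methyl (2RS,3RS)-2-[3,4-bis(methoxymethoxy)phenyl]-7-(methoxymethoxy)-2,3-dihydro-1-benzofuran-3-carboxylate F4. Preparative chromatography on a chiral stationary phase would then deliver 7.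

**Step 10.** What may go wrong: the palladacycle at C4 may fail to form or to turn over next to the congested C3 centre, the many acetal oxygens may tie up the catalyst, or the acrylate may oligomerise at 85 °C under O2. The fallback separates C–H cleavage from C–C bond formation, sets out from 9 and comes back at 14. Carboxylate-directed ortho C–H iodination of 9 (Pd(OAc)2 cat., PhI(OAc)2, iodine, DMF, 60 °C) would give (2S,3S)-2-[3,4-bis(methoxymethoxy)phenyl]-4-iodo-7-(methoxymethoxy)-2,3-dihydro-1-benzofuran-3-carboxylic acid F5. A Mizoroki–Heck reaction of F5 with 13 under ligand-free phase-transfer conditions (Pd(OAc)2, NaHCO3, n-Bu4NCl, DMF, 50 °C), which needs no oxidant, would return to 14.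

**Step 11.** What may go wrong: the liberated formaldehyde may be captured by the electron-rich catechol rings, the deprotection may stall and need forcing conditions that start to cleave the esters, or the C2–O1 bond may ionise once the para-hydroxyl of ring C is free. The fallback is a late protecting-group exchange so that the last step is a buffered fluoride desilylation; it sets out from 7 and 11 and comes back at 15.
- MOM removal from 7 in methanol (HCl, MeOH, 40 °C), where the solvent traps the formaldehyde and cannot scramble a methyl ester, would give methyl (2S,3S)-2-(3,4-dihydroxyphenyl)-7-hydroxy-2,3-dihydro-1-benzofuran-3-carboxylate F6.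
- Silylation (i-Pr3SiCl, imidazole, DMF) would give methyl (2S,3S)-2-[3,4-bis(triisopropylsilyloxy)phenyl]-7-(triisopropylsilyloxy)-2,3-dihydro-1-benzofuran-3-carboxylate F7.
- Me3SnOH cleavage as in step 6 would give (2S,3S)-2-[3,4-bis(triisopropylsilyloxy)phenyl]-7-(triisopropylsilyloxy)-2,3-dihydro-1-benzofuran-3-carboxylic acid F8.
- Phenol-selective silylation of 11 (i-Pr3SiCl 2.1 equiv, imidazole, DMF, 0 °C) would give methyl (2R)-3-[3,4-bis(triisopropylsilyloxy)phenyl]-2-hydroxypropanoate F9.
- Acylation of F9 as in step 9 would give methyl (2R)-3-[3,4-bis(triisopropylsilyloxy)phenyl]-2-(prop-2-enoyloxy)propanoate F10.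
- The olefination of step 10 applied to F8 and F10 would give (2S,3S)-2-[3,4-bis(triisopropylsilyloxy)phenyl]-4-[(E)-3-{[(2R)-3-[3,4-bis(triisopropylsilyloxy)phenyl]-1-methoxy-1-oxopropan-2-yl]oxy}-3-oxoprop-1-enyl]-7-(triisopropylsilyloxy)-2,3-dihydro-1-benzofuran-3-carboxylic acid F11.
- n-Bu4NF/AcOH in THF at 0 °C would then give 15.

## Further compounds

F1 | step 5 | 2-ethynyl-6-(methoxymethoxy)phenol | C#Cc1cccc(OCOC)c1O
F2 | step 5 | 2-{[3,4-bis(methoxymethoxy)phenyl]ethynyl}-6-(methoxymethoxy)phenol | Oc1c(OCOC)cccc1C#Cc1ccc(OCOC)c(OCOC)c1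
F3 | step 5 | methyl 2-[3,4-bis(methoxymethoxy)phenyl]-7-(methoxymethoxy)-1-benzofuran-3-carboxylate | COC(=O)c1c(-c2ccc(OCOC)c(OCOC)c2)oc2c(OCOC)cccc12
F4 | step 5 | racemic methyl (2RS,3RS)-2-[3,4-bis(methoxymethoxy)phenyl]-7-(methoxymethoxy)-2,3-dihydro-1-benzofuran-3-carboxylate | c1ccc(OCOC)c2c1[C@H](C(=O)OC)[C@@H](c1ccc(OCOC)c(OCOC)c1)O2.c1ccc(OCOC)c2c1[C@@H](C(=O)OC)[C@H](c1ccc(OCOC)c(OCOC)c1)O2
F5 | step 10 | (2S,3S)-2-[3,4-bis(methoxymethoxy)phenyl]-4-iodo-7-(methoxymethoxy)-2,3-dihydro-1-benzofuran-3-carboxylic acid | Ic1ccc(OCOC)c2c1[C@H](C(=O)O)[C@@H](c1ccc(OCOC)c(OCOC)c1)O2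
F6 | step 11 | methyl (2S,3S)-2-(3,4-dihydroxyphenyl)-7-hydroxy-2,3-dihydro-1-benzofuran-3-carboxylate | c1ccc(O)c2c1[C@H](C(=O)OC)[C@@H](c1ccc(O)c(O)c1)O2
F7 | step 11 | methyl (2S,3S)-2-[3,4-bis(triisopropylsilyloxy)phenyl]-7-(triisopropylsilyloxy)-2,3-dihydro-1-benzofuran-3-carboxylate | c1ccc(O[Si](C(C)C)(C(C)C)C(C)C)c2c1[C@H](C(=O)OC)[C@@H](c1ccc(O[Si](C(C)C)(C(C)C)C(C)C)c(O[Si](C(C)C)(C(C)C)C(C)C)c1)O2
F8 | step 11 | (2S,3S)-2-[3,4-bis(triisopropylsilyloxy)phenyl]-7-(triisopropylsilyloxy)-2,3-dihydro-1-benzofuran-3-carboxylic acid | c1ccc(O[Si](C(C)C)(C(C)C)C(C)C)c2c1[C@H](C(=O)O)[C@@H](c1ccc(O[Si](C(C)C)(C(C)C)C(C)C)c(O[Si](C(C)C)(C(C)C)C(C)C)c1)O2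
F9 | step 11 | methyl (2R)-3-[3,4-bis(triisopropylsilyloxy)phenyl]-2-hydroxypropanoate | COC(=O)[C@@H](Cc1ccc(O[Si](C(C)C)(C(C)C)C(C)C)c(O[Si](C(C)C)(C(C)C)C(C)C)c1)O
F10 | step 11 | methyl (2R)-3-[3,4-bis(triisopropylsilyloxy)phenyl]-2-(prop-2-enoyloxy)propanoate | COC(=O)[C@@H](Cc1ccc(O[Si](C(C)C)(C(C)C)C(C)C)c(O[Si](C(C)C)(C(C)C)C(C)C)c1)OC(=O)C=C
F11 | step 11 | (2S,3S)-2-[3,4-bis(triisopropylsilyloxy)phenyl]-4-[(E)-3-{[(2R)-3-[3,4-bis(triisopropylsilyloxy)phenyl]-1-methoxy-1-oxopropan-2-yl]oxy}-3-oxoprop-1-enyl]-7-(triisopropylsilyloxy)-2,3-dihydro-1-benzofuran-3-carboxylic acid | COC(=O)[C@@H](Cc1ccc(O[Si](C(C)C)(C(C)C)C(C)C)c(O[Si](C(C)C)(C(C)C)C(C)C)c1)OC(=O)/C=C/c1ccc(O[Si](C(C)C)(C(C)C)C(C)C)c2c1[C@H](C(=O)O)[C@@H](c1ccc(O[Si](C(C)C)(C(C)C)C(C)C)c(O[Si](C(C)C)(C(C)C)C(C)C)c1)O2
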